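**Assumptions (one line each)**
- Superstolide numbering (C1 = lactone carbonyl … C27) is used for every intermediate; in the decalin, β is the face of the C8 methyl group (H9, H11, H13, H14, H17 are β; OMe, O13, C7, C18 are α).
- The (S,S) antipode of the new catalyst in step 9 is taken as the one that gives the drawn enantiomer; if induction is opposite, the (R,R) antipode is used.
- The crotylboronate of step 21 and the aluminium reagent of step 4 are used as pre-formed stock reagents.

**Retrosynthetic overview**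
1. Superstolide A ⇒ desilylation and Yamaguchi macrolactonisation (C1–O23) of a seco-acid, itself from two site-selective Stille couplings (C5–C6, then C19–C20) on a decalin bis(alkenylstannane).
2. Decalin ⇒ 17α-propynyl by axial conjugate alkynylation and enol-triflate reduction; ring A by an enantioselective desymmetrising double Mukaiyama–Michael annulation of 4-ethynyl-4-methylcyclohexadienone with a 1-alkoxy-3-siloxydiene.
3. Key step: the quaternary carbon C8 (methyl plus C7) comes from a Lewis-acid epoxide ring contraction (seven- to six-membered ring, 1,2-alkyl shift) of 4,5-epoxy-4-methylcycloheptanone, made by hydrazone alkylation and ring-closing metathesis.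
4. Side chain C20–C27 ⇒ D-alaninol by crotylboration (C24/C25), allenylzinc propargylation (C22/C23) and hydrostannation/iodination; C1–C5 ⇒ but-2-yn-1-ol.
5. Ring order: seven-membered carbocycle → ring B (by contraction) → ring A (annulation) → 16-membered macrolactone.

## Route

**Core (C7–C19)**

Step 1
Reactants: 1 acetone N,N-dimethylhydrazone; 2 allyl bromide; 3 methallyl bromide
Product: 6 2-methylnona-1,8-dien-5-one, via monoallyl hydrazone 4 (not isolated), via dialkyl hydrazone 5 (not isolated)
Conditions: n-BuLi, THF, −78 → 0 °C, then 2; n-BuLi, −78 → 0 °C, then 3; 1 M HCl, rt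
Reagents that add atoms: water (O)
Why: Corey–Enders azaenolate alkylation: each deprotonation occurs at the less substituted α-carbon, so the two allylic bromides end up on opposite sides of the carbonyl, which mild acid hydrolysis unmasks; no stereocentre.

Step 2
Reactants: 6 2-methylnona-1,8-dien-5-one
Product: 7 4-methylcyclohept-4-en-1-one
Conditions: second-generation Grubbs catalyst (H2IMes)(PCy3)Cl2Ru=CHPh (2 mol%), CH2Cl2 (5 mM), 40 °C
Reagents that add atoms: none
Why: Ring-closing metathesis of the 1,8-diene gives the seven-membered ring with the trisubstituted olefin (future C7=C8) and loses ethylene; no stereocentre.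

Step 3
Reactants: 7 4-methylcyclohept-4-en-1-one
Product: 8 racemic 1-methyl-8-oxabicyclo[5.1.0]octan-4-one
Conditions: mCPBA, CH2Cl2, 0 °C
Reagents that add atoms: mCPBA (OOC(=O)c1cccc(Cl)c1)
Why: Prilezhaev epoxidation of the electron-rich trisubstituted olefin is much faster than Baeyer–Villiger oxidation of the unstrained ketone; the epoxide is racemic, which does not matter because the next product is achiral.

Step 4
Reactants: 8 racemic 1-methyl-8-oxabicyclo[5.1.0]octan-4-one
Product: 9 1-methyl-4-oxocyclohexane-1-carbaldehyde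
Conditions: MeAl(OAr)2 (Ar = 4-bromo-2,6-di-tert-butylphenyl, 2 equiv), CH2Cl2, −78 → −20 °C
Reagents that add atoms: none
Why: Meinwald (semipinacol-type) epoxide rearrangement: the bulky aluminium Lewis acid ionises the tertiary C–O bond and the ring CH2 on the neighbouring carbon migrates anti to it in preference to hydride, contracting the ring and creating quaternary C8 with its methyl group and C7 as a formyl group; the product is achiral.

Step 5
Reactants: 9 1-methyl-4-oxocyclohexane-1-carbaldehyde
Product: 10 4-ethynyl-4-methylcyclohexan-1-one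
Conditions: dimethyl (1-diazo-2-oxopropyl)phosphonate, K2CO3, MeOH, 0 °C → rt
Reagents that add atoms: dimethyl (1-diazo-2-oxopropyl)phosphonate (CC(=O)C(=[N+]=[N-])P(=O)(OC)OC)
Why: Ohira–Bestmann (Seyferth–Gilbert) homologation converts only the aldehyde into the terminal alkyne C7≡C6, a slim rod that later steers both ring-B additions to the face opposite the methyl group.

Step 6
Reactants: 10 4-ethynyl-4-methylcyclohexan-1-one
Product: 11 4-ethynyl-4-methylcyclohexa-2,5-dien-1-one
Conditions: IBX (3.5 equiv), DMSO, 80 °C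
Reagents that add atoms: none
Why: IBX α,β-dehydrogenation (twice) gives the cross-conjugated dienone; the quaternary C4 blocks aromatisation and an ethynyl group cannot be lost the way an acyl group could.

Step 7
Reactants: 12 but-3-yn-2-one
Product: 13 (3E)-4-[(4-methoxyphenyl)methoxy]but-3-en-2-one
Conditions: 4-methoxybenzyl alcohol, PMe3 (5 mol%), CH2Cl2, 0 °C → rt
Reagents that add atoms: 4-methoxybenzyl alcohol (COc1ccc(CO)cc1)
Why: Phosphine-catalysed oxa-Michael addition of the alcohol to the ynone gives the thermodynamically favoured E-β-alkoxy enone.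

Step 8
Reactants: 13 (3E)-4-[(4-methoxyphenyl)methoxy]but-3-en-2-one
Product: 14 (E)-1-[(4-methoxyphenyl)methoxy]-3-(trimethylsilyloxy)buta-1,3-diene
Conditions: TMSOTf, Et3N, Et2O, 0 °C
Reagents that add atoms: TMSOTf (C[Si](C)(C)OS(=O)(=O)C(F)(F)F)
Why: Soft enolisation and O-silylation of the methyl ketone gives the electron-rich 1-alkoxy-3-siloxydiene (Danishefsky type).

Step 9
Reactants: 11 4-ethynyl-4-methylcyclohexa-2,5-dien-1-one; 14 (E)-1-[(4-methoxyphenyl)methoxy]-3-(trimethylsilyloxy)buta-1,3-diene
Product: 16 cis-fused 11,15-diketone (8α-ethynyl, 8β-methyl, 13α-OPMB, Δ16), via silyl enol ether 15 (not isolated)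
Conditions: (S,S)-IDPi acid (BINOL-derived imidodiphosphorimidate, 3,3′-(3,5-(CF3)2C6H3), N-triflyl; 2 mol%), 14 (1.2 equiv), toluene, −60 °C; then AcOH, THF/H2O, 0 °C
Reagents that add atoms: none
Why: Proposed new method: enantioselective desymmetrising annulation under silylium/chiral-counteranion catalysis — the acid is silylated by the diene, the silylium ion pair O-silylates the dienone, the confined anion selects one of the two enantiotopic enone halves, C10 of the diene adds to C9 on the face opposite the C8 methyl (Mukaiyama–Michael), and the resulting C14 silyl enol ether closes onto C13 through a chair with the PMB ether equatorial (second Mukaiyama–Michael), so C8, C9, C13 and C14 are set in one operation with a cis ring fusion and the ring-A substituents α; the closest known reaction type is the IDPi-catalysed Mukaiyama–Michael addition of silyl nucleophiles to simple enones and enoates.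

Step 10
Reactants: 16 cis-fused 11,15-diketone
Product: 17 11α-alcohol (15-enone retained)
Conditions: NaBH4, MeOH/CH2Cl2 (1:1), −78 °C
Reagents that add atoms: none
Why: Chemoselective borohydride reduction of the saturated C11 ketone beside the less electrophilic enone; axial hydride attack on the locked ring-A chair from the β face gives the equatorial 11α-alcohol, cis to the C13 ether.

Step 11
Reactants: 17 11α-alcohol
Product: 18 11α-methyl ether
Conditions: Me3OBF4, 1,8-bis(dimethylamino)naphthalene, CH2Cl2, 0 °C → rt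
Reagents that add atoms: trimethyloxonium tetrafluoroborate (C[O+](C)C.F[B-](F)(F)F)
Why: O-Methylation with Meerwein's salt and a non-nucleophilic base avoids enolate chemistry and β-elimination of the C13 ether; configuration unchanged.

Step 12
Reactants: 18 11α-methyl ether
Product: 20 17α-propynyl C15 enol triflate, via silyl enol ether 19 (not isolated)
Conditions: MeC≡CMgBr, ZnBr2, THF, 0 °C; 18, TMSOTf, −40 °C; then CsF, PhNTf2, DME, rt
Reagents that add atoms: 1-propynylmagnesium bromide (CC#C[Mg]Br); N-phenylbis(trifluoromethanesulfonimide) (O=S(=O)(N(c1ccccc1)S(=O)(=O)C(F)(F)F)C(F)(F)F); TMSOTf, silyl group in 19 only (C[Si](C)(C)OS(=O)(=O)C(F)(F)F)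
Why: Silyl-triflate-promoted conjugate addition of an alkynylzinc halide, then fluoride-mediated conversion of the silyl enol ether into the enol triflate: the triequatorial ring A locks the cis-fused enone with the C8 methyl axial on the β face, so stereoelectronically preferred axial attack of the slim alkynyl group on C17 comes from the α face, anti to that methyl, setting C17 (17α-propynyl).

Step 13
Reactants: 20 17α-propynyl C15 enol triflate
Product: 21 Δ15 decalin PMB ether (8α-ethynyl, 17α-propynyl)
Conditions: Pd(OAc)2 (5 mol%), dppp (5 mol%), Et3SiH, DMF, 60 °C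
Reagents that add atoms: none
Why: Palladium-catalysed hydride reduction of the enol triflate (silane as hydride source, no amine, so the terminal alkyne does not couple) leaves the C15=C16 olefin where the target has it.

Step 14
Reactants: 21 Δ15 decalin PMB ether
Product: 22 13α-alcohol
Conditions: DDQ, CH2Cl2/pH 7 buffer (10:1), 0 °C
Reagents that add atoms: none
Why: Oxidative PMB cleavage by DDQ (benzylic hydride abstraction, hydrolysis of the oxocarbenium ion) frees the C13 alcohol without touching the alkynes or the methyl ether.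

Step 15
Reactants: 22 13α-alcohol
Product: 24 decalin 13α-carbamate, via trichloroacetyl carbamate 23 (not isolated)
Conditions: Cl3CC(O)NCO, CH2Cl2, 0 °C; then K2CO3 (cat.), MeOH, rt
Reagents that add atoms: trichloroacetyl isocyanate (O=C=NC(=O)C(Cl)(Cl)Cl)
Why: Carbamoylation by isocyanate addition and methanolysis of the N-trichloroacetyl group gives the primary carbamate with retention at C13.

**C1–C5 acid**

Step 16
Reactants: 25 but-2-yn-1-ol
Product: 26 (Z)-3-iodobut-2-en-1-ol
Conditions: NaAlH2(OCH2CH2OMe)2, THF, 0 °C → rt; EtOAc; then I2, −78 → 0 °C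
Reagents that add atoms: iodine (II)
Why: Hydroxyl-directed trans-hydroalumination places aluminium at C3 in a five-membered alanate, and iodinolysis with retention gives the Z-vinyl iodide (future C5 with its methyl).

Step 17
Reactants: 26 (Z)-3-iodobut-2-en-1-ol
Product: 28 methyl (2E,4Z)-5-iodohexa-2,4-dienoate, via Z-iodoenal 27 (not isolated)
Conditions: MnO2, Ph3P=CHCO2Me, CH2Cl2, rt
Reagents that add atoms: methyl (triphenylphosphoranylidene)acetate (COC(=O)C=P(c1ccccc1)(c1ccccc1)c1ccccc1)
Why: Tandem allylic oxidation–Wittig olefination traps the isomerisation-prone Z-enal in situ with the stabilised ylide, giving the 2E olefin and keeping the 4Z geometry.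

Step 18
Reactants: 28 methyl (2E,4Z)-5-iodohexa-2,4-dienoate
Product: 29 (2E,4Z)-5-iodohexa-2,4-dienoic acid
Conditions: LiOH, THF/H2O, 0 °C → rt; then 1 M HCl
Reagents that add atoms: lithium hydroxide ([Li+].[OH-])
Why: Saponification of the methyl ester; the vinyl iodide and both olefin geometries are untouched.

**Side chain (C20–C27)**

Step 19
Reactants: 30 D-alaninol
Product: 31 N-[(2R)-1-hydroxypropan-2-yl]acetamide
Conditions: Ac2O (1.05 equiv), MeOH, 0 °C
Reagents that add atoms: acetic anhydride (CC(=O)OC(C)=O)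
Why: Chemoselective N-acetylation (the amine is far more nucleophilic than the alcohol); this centre becomes C26.

Step 20
Reactants: 31 N-[(2R)-1-hydroxypropan-2-yl]acetamide
Product: 32 N-[(2R)-1-oxopropan-2-yl]acetamide
Conditions: Dess–Martin periodinane, CH2Cl2, 0 °C; used crude at once
Reagents that add atoms: none
Why: Dess–Martin oxidation under neutral conditions gives the configurationally labile α-acetamido aldehyde, which is used immediately without chromatography.

Step 21
Reactants: 32 N-[(2R)-1-oxopropan-2-yl]acetamide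
Product: 33 N-[(2R,3S,4S)-3-hydroxy-4-methylhex-5-en-2-yl]acetamide
Conditions: (R,R)-diisopropyl tartrate (E)-crotylboronate, 4 Å MS, toluene, −78 °C
Reagents that add atoms: (R,R)-diisopropyl tartrate (E)-crotylboronate (CC(C)OC(=O)[C@@H]1OB(C/C=C/C)O[C@H]1C(=O)OC(C)C)
Why: Tartrate-controlled crotylboration through a chair (Zimmerman–Traxler) transition state: the E-crotyl geometry gives the 24,25-anti relationship and the (R,R)-tartrate directs attack to the Si face, which is also the Felkin face, giving 25S (25,26-anti).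

Step 22
Reactants: 33 N-[(2R,3S,4S)-3-hydroxy-4-methylhex-5-en-2-yl]acetamide
Product: 34 25-O-TBS ether of 33
Conditions: TBSOTf, 2,6-lutidine, CH2Cl2, −78 → 0 °C
Reagents that add atoms: TBSOTf (CC(C)(C)[Si](C)(C)OS(=O)(=O)C(F)(F)F)
Why: Silylation of the hindered secondary alcohol with the silyl triflate; any O-silyl imidate formed from the amide is hydrolysed on work-up.

Step 23
Reactants: 34 25-O-TBS ether
Product: 36 N-[(2R,3S,4R)-3-(tert-butyldimethylsilyloxy)-4-methyl-5-oxopentan-2-yl]acetamide, via ozonide 35 (not isolated)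
Conditions: O3, CH2Cl2, −78 °C; then PPh3, −78 °C → rt
Reagents that add atoms: ozone ([O-][O+]=O)
Why: Ozonolysis with reductive work-up cleaves the terminal olefin to the C23 aldehyde; low temperature and neutral work-up avoid epimerisation at C24.

Step 24
Reactants: 37 (S)-but-3-yn-2-ol
Product: 38 (S)-but-3-yn-2-yl methanesulfonate
Conditions: MsCl, Et3N, CH2Cl2, −78 °C
Reagents that add atoms: methanesulfonyl chloride (CS(=O)(=O)Cl)
Why: Sulfonylation of the propargylic alcohol with retention (no bond to the stereocentre is broken).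

Step 25
Reactants: 36 C23 aldehyde; 38 (S)-but-3-yn-2-yl methanesulfonate
Product: 39 N-[(2R,3S,4S,5R,6R)-3-(tert-butyldimethylsilyloxy)-5-hydroxy-4,6-dimethyloct-7-yn-2-yl]acetamide
Conditions: Pd(OAc)2 (5 mol%), PPh3 (5 mol%), Et2Zn (3.5 equiv), THF, −78 → −20 °C
Reagents that add atoms: none
Why: Marshall propargylation: zerovalent palladium displaces the mesylate in an anti SN2′ sense, transmetallation gives a configurationally defined allenylzinc, and its cyclic SE2′ addition gives the anti homopropargylic alcohol; the (S)-mesylate gives 22R,23R, matched with Felkin control from C24 (23,24-syn).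

Step 26
Reactants: 39 homopropargylic alcohol
Product: 41 (E)-vinyl iodide N-[(2R,3S,4S,5R,6R,7E)-3-(tert-butyldimethylsilyloxy)-5-hydroxy-8-iodo-4,6-dimethyloct-7-en-2-yl]acetamide, via vinylstannane 40 (not isolated)
Conditions: Bu3SnH, PdCl2(PPh3)2 (3 mol%), THF, 0 °C; then I2, CH2Cl2, 0 °C
Reagents that add atoms: iodine (II); tributyltin hydride, tin in 40 only (CCCC[SnH](CCCC)CCCC)
Why: Palladium-catalysed syn-hydrostannation puts tin on the unhindered terminal carbon (E), and iododestannylation proceeds with retention.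

**Fragment union**

Step 27
Reactants: 24 decalin 13α-carbamate
Product: 42 decalin bis(alkenylstannane)
Conditions: Bu3SnH (2.5 equiv), PdCl2(PPh3)2 (5 mol%), THF, 0 °C → rt
Reagents that add atoms: tributyltin hydride (CCCC[SnH](CCCC)CCCC)
Why: Palladium-catalysed syn-hydrostannation of both alkynes: tin goes to the terminal carbon of the neopentyl-type alkyne (C6) and to the methyl-bearing carbon of the internal alkyne (C19, distal to branched C17), giving the E geometry required at C6=C7 and C18=C19.

Step 28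
Reactants: 42 decalin bis(alkenylstannane); 29 (2E,4Z)-5-iodohexa-2,4-dienoic acid
Product: 43 C1–C19 trienoic acid with the C19 stannane intact
Conditions: Pd2(dba)3 (5 mol%), AsPh3 (20 mol%), iPr2NEt, NMP, rt
Reagents that add atoms: none
Why: Stille coupling: the unhindered disubstituted alkenylstannane at C6 transmetallates far faster than the α-methyl stannane at C19, so only the C5–C6 bond forms, with retention of all olefin geometries (2E,4Z,6E).

Step 29
Reactants: 43 trienoic acid C19 stannane; 41 side-chain (E)-vinyl iodide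
Product: 44 seco-acid (23-OH, 25-OTBS)
Conditions: Pd2(dba)3 (10 mol%), AsPh3 (40 mol%), CuI (20 mol%), iPr2NEt, NMP, 40 °C
Reagents that add atoms: none
Why: Copper-assisted Stille coupling of the remaining hindered alkenylstannane with the E-vinyl iodide forms C19–C20 with retention, completing the 18E,20E diene.

Step 30
Reactants: 44 seco-acid
Product: 46 25-O-TBS-superstolide A, via mixed anhydride 45 (not isolated)
Conditions: 2,4,6-Cl3C6H2COCl, Et3N, THF, rt; then DMAP, toluene (0.5 mM), 60 °C
Reagents that add atoms: 2,4,6-trichlorobenzoyl chloride, atoms in 45 only (O=C(Cl)c1c(Cl)cc(Cl)cc1Cl)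
Why: Yamaguchi macrolactonisation: the mixed anhydride acylates DMAP and the only free hydroxyl group (C23) closes the 16-membered lactone under high dilution; the carbamate and amide nitrogens are too weakly nucleophilic to compete.

Step 31
Reactants: 46 25-O-TBS-superstolide A
Product: 47 superstolide A
Conditions: HF·pyridine, pyridine, THF, 0 °C → rt
Reagents that add atoms: none
Why: Buffered fluoride cleavage of the silyl ether leaves the lactone, carbamate and polyenes intact.

## Compound list

1 | acetone N,N-dimethylhydrazone | CC(C)=NN(C)C | starting material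
2 | allyl bromide | C=CCBr | starting material
3 | methallyl bromide (3-bromo-2-methylprop-1-ene) | C=C(C)CBr | starting material
4 | hex-5-en-2-one N,N-dimethylhydrazone | C=CCCC(C)=NN(C)C | intermediate (not isolated)
5 | 2-methylnona-1,8-dien-5-one N,N-dimethylhydrazone | C=CCCC(CCC(C)=C)=NN(C)C | intermediate (not isolated)
6 | 2-methylnona-1,8-dien-5-one | C=CCCC(=O)CCC(C)=C | intermediate
7 | 4-methylcyclohept-4-en-1-one | CC1=CCCC(=O)CC1 | intermediate
8 | racemic cis-1-methyl-8-oxabicyclo[5.1.0]octan-4-one (one enantiomer drawn) | C[C@@]12CCC(=O)CC[C@@H]1O2 | intermediate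
9 | 1-methyl-4-oxocyclohexane-1-carbaldehyde | CC1(C=O)CCC(=O)CC1 | intermediate
10 | 4-ethynyl-4-methylcyclohexan-1-one | C#CC1(C)CCC(=O)CC1 | intermediate
11 | 4-ethynyl-4-methylcyclohexa-2,5-dien-1-one | C#CC1(C)C=CC(=O)C=C1 | intermediate
12 | but-3-yn-2-one | CC(=O)C#C | starting material
13 | (3E)-4-[(4-methoxyphenyl)methoxy]but-3-en-2-one | CC(=O)/C=C/OCc1ccc(OC)cc1 | intermediate
14 | (E)-1-[(4-methoxyphenyl)methoxy]-3-(trimethylsilyloxy)buta-1,3-diene | C=C(O[Si](C)(C)C)/C=C/OCc1ccc(OC)cc1 | intermediate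
15 | cis-fused (9β-H,14β-H) 8α-ethynyl-8β-methyl-13α-(4-methoxybenzyloxy)-11-(trimethylsilyloxy)bicyclo[4.4.0]deca-11,16-dien-15-one (superstolide locants) | C[Si](C)(C)OC1=C[C@H](OCc3ccc(OC)cc3)[C@@H]2C(=O)C=C[C@](C)(C#C)[C@@H]2C1 | intermediate (not isolated)
16 | cis-8α-ethynyl-4α-[(4-methoxyphenyl)methoxy]-8β-methyl-3,4,4a,8a-tetrahydronaphthalene-2,5(1H,8H)-dione (4aβ-H,8aβ-H; C11 and C15 ketones) | O=C1C[C@H](OCc3ccc(OC)cc3)[C@@H]2C(=O)C=C[C@](C)(C#C)[C@@H]2C1 | intermediate
17 | 11α-hydroxy analogue of 16 (C11 equatorial alcohol, 15-enone) | O[C@@H]1C[C@H](OCc3ccc(OC)cc3)[C@@H]2C(=O)C=C[C@](C)(C#C)[C@@H]2C1 | intermediate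
18 | 11α-methoxy-13α-(4-methoxybenzyloxy)-8α-ethynyl-8β-methyl cis-decal-16-en-15-one | CO[C@@H]1C[C@H](OCc3ccc(OC)cc3)[C@@H]2C(=O)C=C[C@](C)(C#C)[C@@H]2C1 | intermediate
19 | C15 trimethylsilyl enol ether (Δ15) of the 17α-propynyl ketone | CO[C@@H]1C[C@H](OCc3ccc(OC)cc3)[C@@H]2C(O[Si](C)(C)C)=C[C@H](C#CC)[C@](C)(C#C)[C@@H]2C1 | intermediate (not isolated)
20 | C15 enol triflate (Δ15), 17α-(prop-1-ynyl), 8α-ethynyl, 8β-methyl, 11α-OMe, 13α-OPMB cis-decalin | CO[C@@H]1C[C@H](OCc3ccc(OC)cc3)[C@@H]2C(OS(=O)(=O)C(F)(F)F)=C[C@H](C#CC)[C@](C)(C#C)[C@@H]2C1 | intermediate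
21 | Δ15 cis-decalin: 8α-ethynyl-8β-methyl-17α-(prop-1-ynyl)-11α-methoxy-13α-(4-methoxybenzyloxy) | CO[C@@H]1C[C@H](OCc3ccc(OC)cc3)[C@@H]2C=C[C@H](C#CC)[C@](C)(C#C)[C@@H]2C1 | intermediate
22 | 13α-alcohol of 21 | CO[C@@H]1C[C@H](O)[C@@H]2C=C[C@H](C#CC)[C@](C)(C#C)[C@@H]2C1 | intermediate
23 | 13α-O-(N-trichloroacetylcarbamate) of 22 | CO[C@@H]1C[C@H](OC(=O)NC(=O)C(Cl)(Cl)Cl)[C@@H]2C=C[C@H](C#CC)[C@](C)(C#C)[C@@H]2C1 | intermediate (not isolated)
24 | 13α-carbamate of 22 (decalin core, C6–C19) | CO[C@@H]1C[C@H](OC(N)=O)[C@@H]2C=C[C@H](C#CC)[C@](C)(C#C)[C@@H]2C1 | intermediate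
25 | but-2-yn-1-ol | CC#CCO | starting material
26 | (Z)-3-iodobut-2-en-1-ol | C/C(I)=C/CO | intermediate
27 | (Z)-3-iodobut-2-enal | C/C(I)=C/C=O | intermediate (not isolated)
28 | methyl (2E,4Z)-5-iodohexa-2,4-dienoate | C/C(I)=C/C=C/C(=O)OC | intermediate
29 | (2E,4Z)-5-iodohexa-2,4-dienoic acid | C/C(I)=C/C=C/C(=O)O | intermediate
30 | D-alaninol, (R)-2-aminopropan-1-ol | C[C@@H](N)CO | starting material
31 | N-[(2R)-1-hydroxypropan-2-yl]acetamide | C[C@@H](NC(C)=O)CO | intermediate
32 | N-[(2R)-1-oxopropan-2-yl]acetamide | C[C@@H](NC(C)=O)C=O | intermediate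
33 | N-[(2R,3S,4S)-3-hydroxy-4-methylhex-5-en-2-yl]acetamide | C=C[C@H](C)[C@H](O)[C@@H](C)NC(C)=O | intermediate
34 | N-[(2R,3S,4S)-3-(tert-butyldimethylsilyloxy)-4-methylhex-5-en-2-yl]acetamide | C=C[C@H](C)[C@H](O[Si](C)(C)C(C)(C)C)[C@@H](C)NC(C)=O | intermediate
35 | 1,2,4-trioxolane (ozonide) of 34, mixture at the ring carbon | C1OOC(O1)[C@H](C)[C@H](O[Si](C)(C)C(C)(C)C)[C@@H](C)NC(C)=O | intermediate (not isolated)
36 | N-[(2R,3S,4R)-3-(tert-butyldimethylsilyloxy)-4-methyl-5-oxopentan-2-yl]acetamide | O=C[C@H](C)[C@H](O[Si](C)(C)C(C)(C)C)[C@@H](C)NC(C)=O | intermediate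
37 | (S)-but-3-yn-2-ol | C[C@H](O)C#C | starting material
38 | (S)-but-3-yn-2-yl methanesulfonate | C[C@H](OS(C)(=O)=O)C#C | intermediate
39 | N-[(2R,3S,4S,5R,6R)-3-(tert-butyldimethylsilyloxy)-5-hydroxy-4,6-dimethyloct-7-yn-2-yl]acetamide | C#C[C@@H](C)[C@H]([C@H](C)[C@H](O[Si](C)(C)C(C)(C)C)[C@@H](C)NC(C)=O)O | intermediate
40 | (7E)-8-(tributylstannyl) analogue of 41 | CCCC[Sn](CCCC)(CCCC)/C=C/[C@@H](C)[C@H]([C@H](C)[C@H](O[Si](C)(C)C(C)(C)C)[C@@H](C)NC(C)=O)O | intermediate (not isolated)
41 | N-[(2R,3S,4S,5R,6R,7E)-3-(tert-butyldimethylsilyloxy)-5-hydroxy-8-iodo-4,6-dimethyloct-7-en-2-yl]acetamide | I/C=C/[C@@H](C)[C@H]([C@H](C)[C@H](O[Si](C)(C)C(C)(C)C)[C@@H](C)NC(C)=O)O | intermediate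
42 | decalin core with (E)-2-(tributylstannyl)vinyl at C8 and (E)-2-(tributylstannyl)prop-1-enyl at C17 | CO[C@@H]1C[C@H](OC(N)=O)[C@@H]2C=C[C@H](/C=C(\C)[Sn](CCCC)(CCCC)CCCC)[C@](C)(/C=C/[Sn](CCCC)(CCCC)CCCC)[C@@H]2C1 | intermediate
43 | (2E,4Z,6E)-trienoic acid (C1–C7 on C8) with the C19 tributylstannane at C17 | CO[C@@H]1C[C@H](OC(N)=O)[C@@H]2C=C[C@H](/C=C(\C)[Sn](CCCC)(CCCC)CCCC)[C@](C)(/C=C/C(C)=C\C=C\C(O)=O)[C@@H]2C1 | intermediate
44 | seco-acid of 25-O-TBS-superstolide A (free C23-OH and C1 acid) | CO[C@@H]1C[C@H](OC(N)=O)[C@@H]2C=C[C@H](/C=C(C)/C=C/[C@@H](C)[C@H]([C@H](C)[C@H](O[Si](C)(C)C(C)(C)C)[C@@H](C)NC(C)=O)O)[C@](C)(/C=C/C(C)=C\C=C\C(O)=O)[C@@H]2C1 | intermediate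
45 | mixed 2,4,6-trichlorobenzoic anhydride of 44 | CO[C@@H]1C[C@H](OC(N)=O)[C@@H]2C=C[C@H](/C=C(C)/C=C/[C@@H](C)[C@H]([C@H](C)[C@H](O[Si](C)(C)C(C)(C)C)[C@@H](C)NC(C)=O)O)[C@](C)(/C=C/C(C)=C\C=C\C(=O)OC(=O)c3c(Cl)cc(Cl)cc3Cl)[C@@H]2C1 | intermediate (not isolated)
46 | 25-O-(tert-butyldimethylsilyl)superstolide A | CO[C@@H]1C[C@H](OC(N)=O)[C@@H]2C=C[C@@H]3/C=C(C)/C=C/[C@@H](C)[C@H]([C@H](C)[C@H](O[Si](C)(C)C(C)(C)C)[C@@H](C)NC(C)=O)OC(=O)/C=C/C=C(C)\C=C\[C@]3(C)[C@@H]2C1 | intermediate
47 | superstolide A (8R,9R,11S,13S,14R,17R,22R,23R,24R,25S,26R; 2E,4Z,6E,18E,20E) | CO[C@@H]1C[C@H](OC(N)=O)[C@@H]2C=C[C@@H]3/C=C(C)/C=C/[C@@H](C)[C@H]([C@H](C)[C@H](O)[C@@H](C)NC(C)=O)OC(=O)/C=C/C=C(C)\C=C\[C@]3(C)[C@@H]2C1 | target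

## Step count and risks

Total: 31 steps. Longest linear sequence: 18 steps (1–6, 9–15, 27–31).

**Step 9 (the proposed new annulation).** Enantioselectivity, facial selectivity and clean double C–C bond formation on this dienone are all unproven. Fallback, from 11 and 14 back to 16: run the same bond construction with the achiral Lewis acid Me3SiNTf2 (1 mol%, CH2Cl2, −78 °C; known silyl-triflimide Mukaiyama–Michael chemistry). This gives 15 as a racemate, that is, together with the enantiomeric silyl enol ether F1. Buffered hydrolysis gives 16 together with the enantiomeric diketone F2. The enantiomers are separated by preparative chromatography on a polysaccharide chiral stationary phase, so resolution replaces asymmetric catalysis, and 16 re-enters at step 10.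

**Step 12 (conjugate alkynylation next to the quaternary carbon).** The nucleophile must enter on the α face, 1,3-syn to C10, and the β-carbon is neopentyl. Fallback, from 18 back to 21 (bypassing 20 and step 13): Luche reduction of 18 (NaBH4, CeCl3·7H2O, MeOH, −78 °C) from the less hindered β face gives the 15α-allylic alcohol F3. Mitsunobu inversion with picolinic acid (PPh3, DIAD, THF) gives the 15β-picolinate F4. Copper-mediated anti SN2′ substitution with the propynylcopper reagent (MeC≡CMgBr, CuBr·SMe2, THF, −40 °C) then delivers the propynyl group to C17 anti to the leaving group, on the α face, and moves the olefin to C15=C16, giving 21 directly. Here the C17 configuration is fixed by the leaving group and not by facial bias.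

**Step 29 (Stille coupling of the hindered α-methyl alkenylstannane).** Transmetallation may be too slow and protodestannylation may win. Fallback, from 43 and 39 back to 44: iododestannylation of 43 (I2, CH2Cl2, 0 °C) gives the C19 vinyl iodide acid F5. Zirconium-catalysed hydroboration of alkyne 39 (pinacolborane, Cp2Zr(H)Cl 10 mol%, Et3N, 60 °C) gives the side-chain (E)-alkenylboronate F6. Suzuki coupling of F5 with F6 (Pd(PPh3)4, aq. K3PO4, THF, rt) reverses the polarity, with oxidative addition now at the hindered partner, and gives 44.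

## Further compounds

F1 | step 9 | enantiomer of silyl enol ether 15 | C[Si](C)(C)OC1=C[C@@H](OCc3ccc(OC)cc3)[C@H]2C(=O)C=C[C@@](C)(C#C)[C@H]2C1
F2 | step 9 | enantiomer of diketone 16 | O=C1C[C@@H](OCc3ccc(OC)cc3)[C@H]2C(=O)C=C[C@@](C)(C#C)[C@H]2C1
F3 | step 12 | 15α-allylic alcohol from 18 (Δ16) | CO[C@@H]1C[C@H](OCc3ccc(OC)cc3)[C@@H]2[C@H](O)C=C[C@](C)(C#C)[C@@H]2C1
F4 | step 12 | 15β-picolinate (pyridine-2-carboxylate) of the inverted allylic alcohol | CO[C@@H]1C[C@H](OCc3ccc(OC)cc3)[C@@H]2[C@@H](OC(=O)c3ccccn3)C=C[C@](C)(C#C)[C@@H]2C1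
F5 | step 29 | C19 vinyl iodide trienoic acid (iodide in place of the stannane of 43) | CO[C@@H]1C[C@H](OC(N)=O)[C@@H]2C=C[C@H](/C=C(\C)I)[C@](C)(/C=C/C(C)=C\C=C\C(O)=O)[C@@H]2C1
F6 | step 29 | side-chain (E)-alkenylboronic acid pinacol ester from 39 | CC1(C)OB(/C=C/[C@@H](C)[C@H]([C@H](C)[C@H](O[Si](C)(C)C(C)(C)C)[C@@H](C)NC(C)=O)O)OC1(C)C
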